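**Retrosynthetic overview**

- Ring B carries oxygen at C6 and C10 on either side of the fusion bond C1–C5, and C1 is quaternary. C9–C10(O)–C1 is therefore read as an oxyallyl cation, C5=C6(OSi)–C7=C8 as a 2-siloxydiene, and C2–C3–C4 of ring A as the tether between them.
- Key disconnection: C1–C5 and C8–C9 together, by intramolecular (4+3) cycloaddition of an acyclic α-chloro ketone. Rings A and B form in the same step; no ring exists before it.
- After the cycloaddition: C6 enol ether → ketone → 6α-alcohol (chelation by O4) → aroate; C10 ketone → C8=C9 enone → 10α-alcohol → tiglate; desilylation.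
- Before it: the chloromethyl ketone is made from a Weinreb amide and LiCH2Cl only after the siloxydiene is in place. Both chain ends come from the C1 methyl ketone and C6 aldehyde of ozonised (S)-terpinen-4-ol silyl ether, which supplies C4.

Key step: step 10

Remark: daucane numbering is used for all intermediates; β is the face of the bicycle that carries the C1 methyl group, α the opposite face. (E)-1-Bromoprop-1-ene is taken as the pure E isomer. C6 (until it is oxidised) and C1 (until it is ionised) are carried as epimer mixtures, so their descriptors are left open in the SMILES.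

**Route**

Step 1
Reactants: 1 (S)-terpinen-4-ol
Product: 2 (S)-terpinen-4-ol triethylsilyl ether
Conditions: TESOTf, 2,6-lutidine, CH2Cl2, −78 → 0 °C
Reagents that add atoms: triethylsilyl triflate, CC[Si](CC)(CC)OS(=O)(=O)C(F)(F)F
Why: Silylation of the hindered tertiary alcohol with a silyl triflate is standard and leaves C4 untouched; the ether prevents hemiketal formation after ozonolysis and later keeps O4 from capturing the oxyallyl cation.

Step 2
Reactants: 2 (S)-terpinen-4-ol triethylsilyl ether
Product: 4 (3S)-6-oxo-3-(propan-2-yl)-3-(triethylsilyloxy)heptanal, via ozonide 3 (not isolated)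
Conditions: O3, CH2Cl2, −78 °C; PPh3, −78 °C → rt
Reagents that add atoms: ozone, [O-][O+]=O
Why: Ozonolysis with reductive work-up cleaves the only alkene and should give the C1 methyl ketone and the C6 aldehyde as two differentiated carbonyl groups, with C4 unchanged.

Step 3
Reactants: 4 (3S)-6-oxo-3-(propan-2-yl)-3-(triethylsilyloxy)heptanal; 5 (E)-1-bromoprop-1-ene
Product: 7 (8E)-7-hydroxy-5-(propan-2-yl)-5-(triethylsilyloxy)dec-8-en-2-one (C4 as in 1; both C6 epimers), via (E)-prop-1-enylchromium dichloride 6 (not isolated)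
Conditions: CrCl2 (4 equiv), NiCl2 (2 mol %), DMF, rt
Reagents that add atoms: CrCl2, Cl[Cr]Cl (chromium and chloride in 6 only)
Why: The Nozaki–Hiyama–Kishi alkenylation adds the alkenylchromium reagent to the aldehyde and not to the methyl ketone, and it keeps the E geometry; the new C6 carbinol forms without control and is oxidised in step 6.

Step 4
Reactants: 7 (8E)-7-hydroxy-5-(propan-2-yl)-5-(triethylsilyloxy)dec-8-en-2-one
Product: 8 (2E)-9-methyl-6-(propan-2-yl)-6-(triethylsilyloxy)deca-2,9-dien-4-ol (both carbinol epimers)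
Conditions: Ph3PCH3Br, KOtBu (3 equiv each), THF, 0 °C → rt
Reagents that add atoms: methyltriphenylphosphonium bromide, C[P+](c1ccccc1)(c1ccccc1)c1ccccc1.[Br-]
Why: Wittig methylenation of the unhindered methyl ketone brings in C10; the secondary alkoxide formed by the excess ylide is inert.

Step 5
Reactants: 8 (2E)-9-methyl-6-(propan-2-yl)-6-(triethylsilyloxy)deca-2,9-dien-4-ol
Product: 10 (8E)-2-methyl-5-(propan-2-yl)-5-(triethylsilyloxy)dec-8-ene-1,7-diol (C1 and C6 epimer mixture), via B-alkyl-9-BBN borinate 9 (not isolated)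
Conditions: 9-BBN (2.5 equiv), THF, 0 °C → rt; NaOH, H2O2, 0 °C
Reagents that add atoms: 9-borabicyclo[3.3.1]nonane, B1C2CCCC1CCC2 (boron in 9 only); hydrogen peroxide, OO
Why: Hydroboration–oxidation with 9-BBN is anti-Markovnikov and much faster on the 1,1-disubstituted terminal alkene than on the internal E alkene; the C1 centre forms without control and is erased in step 10.

Step 6
Reactants: 10 (8E)-2-methyl-5-(propan-2-yl)-5-(triethylsilyloxy)dec-8-ene-1,7-diol
Product: 11 (8E)-2-methyl-7-oxo-5-(propan-2-yl)-5-(triethylsilyloxy)dec-8-enoic acid (C1 epimers)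
Conditions: TEMPO (0.2 equiv), PhI(OAc)2 (3.5 equiv), MeCN/H2O 1:1, rt
Reagents that add atoms: water, O
Why: Oxoammonium (TEMPO/PhI(OAc)2) oxidation in aqueous acetonitrile takes the primary alcohol to the acid through the aldehyde hydrate and the allylic alcohol to the E-enone in one operation, removing the C6 stereocentre.

Step 7
Reactants: 11 (8E)-2-methyl-7-oxo-5-(propan-2-yl)-5-(triethylsilyloxy)dec-8-enoic acid
Product: 12 (8E)-N-methoxy-N,2-dimethyl-7-oxo-5-(propan-2-yl)-5-(triethylsilyloxy)dec-8-enamide (C1 epimers)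
Conditions: MeNHOMe·HCl, EDC·HCl, HOBt, N-methylmorpholine, CH2Cl2, 0 °C → rt
Reagents that add atoms: N,O-dimethylhydroxylamine hydrochloride, CNOC.Cl
Why: Carbodiimide amide coupling gives the Weinreb amide, an acyl group that is not enolised under soft conditions, so the next step touches only the enone.

Step 8
Reactants: 12 (8E)-N-methoxy-N,2-dimethyl-7-oxo-5-(propan-2-yl)-5-(triethylsilyloxy)dec-8-enamide
Product: 13 (6Z,8E)-7-(tert-butyldimethylsilyloxy)-N-methoxy-N,2-dimethyl-5-(propan-2-yl)-5-(triethylsilyloxy)deca-6,8-dienamide (C1 epimers)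
Conditions: TBSOTf (1.3 equiv), Et3N (3 equiv), CH2Cl2, −78 → −20 °C
Reagents that add atoms: tert-butyldimethylsilyl triflate, CC(C)(C)[Si](C)(C)OS(=O)(=O)C(F)(F)F
Why: Soft enolisation (silyl triflate and amine) of the enone at C5, its only α′ position, gives the cross-conjugated 2-siloxydiene, with the silyloxy group cis to C4 because the quaternary C4 avoids the vinyl group; the tert-butyldimethylsilyl group is chosen so that the diene survives step 9.

Step 9
Reactants: 13 (6Z,8E)-7-(tert-butyldimethylsilyloxy)-N-methoxy-N,2-dimethyl-5-(propan-2-yl)-5-(triethylsilyloxy)deca-6,8-dienamide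
Product: 15 (7Z,9E)-8-(tert-butyldimethylsilyloxy)-1-chloro-3-methyl-6-(propan-2-yl)-6-(triethylsilyloxy)undeca-7,9-dien-2-one (C1 epimers; the cycloaddition precursor), via lithium hemiaminal adduct 14 (not isolated)
Conditions: ICH2Cl (3 equiv), MeLi·LiBr (2.8 equiv), THF, −78 °C; pH 7 buffer, −78 → 0 °C
Reagents that add atoms: chloroiodomethane, ClCI; methyllithium, [Li]C (lithium in 14 only)
Why: Chloromethyllithium made in the flask adds once to the Weinreb amide and the chelated adduct releases the chloromethyl ketone only on work-up (carbenoid homologation), so an α-chloro ketone and an enone never have to be enolised in the same flask.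

Step 10
Reactants: 15 (7Z,9E)-8-(tert-butyldimethylsilyloxy)-1-chloro-3-methyl-6-(propan-2-yl)-6-(triethylsilyloxy)undeca-7,9-dien-2-one
Product: 17 6-(tert-butyldimethylsilyloxy)-4α-(triethylsilyloxy)-5βH-dauc-6-en-10-one (1β-Me; 4β-iPr; 8α-Me), via oxyallyl cation 16 (not isolated)
Conditions: Et3N (3 equiv, slow addition), LiClO4 (3 M), Et2O, rt, 0.005 M
Reagents that add atoms: none
Why: Lithium-assisted enolisation of 15 at C1 by Et3N and loss of chloride from C9 give the oxyallyl cation 16 (the C1 configuration of 15 is erased), which adds across the s-cis siloxydiene in an intramolecular (4+3) cycloaddition of the Föhlisch type, the bond C1–C5 from the nucleophilic enol-ether carbon running ahead of C8–C9. Ring A closes in a 5-exo mode through the C2–C3–C4 tether onto C5, and ring B closes as the seven-membered ring of the cycloaddition when C9 bonds to the diene terminus C8 (a 7-endo closure if the process is stepwise), leaving C10 as the ketone and C6 as the silyl enol ether. Diene face and C5: with C3 held above the diene plane, allylic 1,3-strain against the cis silyloxy group on C6 places the C4 oxygen rather than the isopropyl group in the plane, so C5 should form with its hydrogen cis to the isopropyl group. C1: the tether can only span from the position syn to the oxyallyl oxygen, and the compact (boat-like) approach, in which C10–O lies over C6–C7 and the C1 methyl points away from the C6 silyloxy group, gives the cis ring fusion with the C1 methyl cis to H-5 and hence cis to the isopropyl group at C4; C8 follows from suprafacial addition to the E alkene and is erased in step 15. The step therefore needs compact over extended approach on that diene face, (4+3) closure at C8 over (3+2) closure at C6, and ionisation faster than N-alkylation of Et3N by the primary chloride; the concentrated LiClO4 medium, high dilution and slow addition of the amine serve these ends.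

Step 11
Reactants: 17 6-(tert-butyldimethylsilyloxy)-4α-(triethylsilyloxy)-5βH-dauc-6-en-10-one
Product: 18 4α-hydroxy-5βH-daucane-6,10-dione (1β-Me; 4β-iPr; 8α-Me)
Conditions: aq. HF (48 %), MeCN, 0 °C → rt
Reagents that add atoms: none
Why: Fluoride-assisted protodesilylation hydrolyses the silyl enol ether to the C6 ketone (protonation at C7) and cleaves the tertiary silyl ether under weakly acidic conditions that should neither epimerise C5 nor start retro-aldol cleavage or dehydration of the β-hydroxy ketone.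

Step 12
Reactants: 18 4α-hydroxy-5βH-daucane-6,10-dione
Product: 20 4α,6α-dihydroxy-5βH-daucan-10-one, via O4-diethylboryl chelate 19 (not isolated)
Conditions: Et2BOMe, THF/MeOH 4:1, 0 → −78 °C; NaBH4, −78 °C; H2O2, pH 7 buffer, 0 °C
Reagents that add atoms: diethylmethoxyborane, CCB(CC)OC (boron in 19 only)
Why: In the Narasaka–Prasad reduction the boron chelate between O4 and the C6 carbonyl activates C6 over the unchelated C10 ketone next to the quaternary C1 and covers the α face, so external hydride should add from the convex β face and give the 6α-alcohol syn to the 4α-hydroxyl.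

Step 13
Reactants: 21 4-hydroxybenzoic acid
Product: 23 4-(tert-butyldimethylsilyloxy)benzoic acid, via bis-silyl benzoate 22 (not isolated)
Conditions: TBSCl (2.2 equiv), imidazole, DMF, rt; AcOH/THF/H2O, rt
Reagents that add atoms: tert-butyldimethylsilyl chloride, CC(C)(C)[Si](C)(C)Cl
Why: Silylation of both acidic groups followed by selective hydrolysis of the labile silyl ester leaves the phenol protected as the aryl silyl ether.

Step 14
Reactants: 20 4α,6α-dihydroxy-5βH-daucan-10-one; 23 4-(tert-butyldimethylsilyloxy)benzoic acid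
Product: 24 6α-[4-(tert-butyldimethylsilyloxy)benzoyloxy]-4α-hydroxy-5βH-daucan-10-one
Conditions: EDC·HCl, DMAP, CH2Cl2, rt → 40 °C
Reagents that add atoms: none
Why: Steglich esterification acylates the secondary C6 hydroxyl with retention while the tertiary C4 hydroxyl does not react.

Step 15
Reactants: 24 6α-[4-(tert-butyldimethylsilyloxy)benzoyloxy]-4α-hydroxy-5βH-daucan-10-one
Product: 26 6α-[4-(tert-butyldimethylsilyloxy)benzoyloxy]-4α-(trimethylsilyloxy)-5βH-dauc-8-en-10-one, via bis-trimethylsilyl enol ether 25 (not isolated)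
Conditions: TMSOTf (2.5 equiv), Et3N, CH2Cl2, 0 °C; Pd(OAc)2 (1.1 equiv), MeCN, rt
Reagents that add atoms: trimethylsilyl triflate, C[Si](C)(C)OS(=O)(=O)C(F)(F)F
Why: In this Saegusa–Ito oxidation the C10 ketone can enolise only toward C9 because C1 is quaternary, and β-hydride elimination of H-8 from the palladium enolate gives the C8=C9 enone and erases C8; the silyl triflate also caps O4.

Step 16
Reactants: 26 6α-[4-(tert-butyldimethylsilyloxy)benzoyloxy]-4α-(trimethylsilyloxy)-5βH-dauc-8-en-10-one
Product: 27 6α-[4-(tert-butyldimethylsilyloxy)benzoyloxy]-4α-(trimethylsilyloxy)-5βH-dauc-8-en-10α-ol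
Conditions: CeCl3·7H2O, NaBH4, MeOH, −78 °C
Reagents that add atoms: none
Why: Luche reduction is 1,2-selective, and hydride should come from the convex β face because the α face of C10 is screened by ring A and the silyloxy group at C4, which sets the 10α-alcohol.

Step 17
Reactants: 27 6α-[4-(tert-butyldimethylsilyloxy)benzoyloxy]-4α-(trimethylsilyloxy)-5βH-dauc-8-en-10α-ol; 28 tiglic acid
Product: 30 6α-[4-(tert-butyldimethylsilyloxy)benzoyloxy]-10α-tigloyloxy-4α-(trimethylsilyloxy)-5βH-dauc-8-ene, via mixed anhydride 29 (not isolated)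
Conditions: 2,4,6-trichlorobenzoyl chloride, Et3N, THF, rt; DMAP, toluene, rt → 60 °C
Reagents that add atoms: 2,4,6-trichlorobenzoyl chloride, O=C(Cl)c1c(Cl)cc(Cl)cc1Cl (in 29 only)
Why: Yamaguchi esterification through the mixed anhydride acylates the hindered allylic alcohol next to the quaternary C1 with retention at C10, and the E geometry of the tigloyl group is the stable one.

Step 18
Reactants: 30 6α-[4-(tert-butyldimethylsilyloxy)benzoyloxy]-10α-tigloyloxy-4α-(trimethylsilyloxy)-5βH-dauc-8-ene
Product: 31 target, 6α-(4-hydroxybenzoyloxy)-10α-tigloyloxy-5βH-dauc-8-en-4α-ol (CNP0273650.13)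
Conditions: HF·pyridine, pyridine, THF, 0 °C → rt
Reagents that add atoms: none
Why: Buffered fluoride desilylation removes the aryl silyl ether and the tertiary trimethylsilyl ether without hydrolysing either ester or ionising the allylic tiglate.

**Compound list**

1 | (S)-terpinen-4-ol, (1S)-4-methyl-1-(propan-2-yl)cyclohex-3-en-1-ol | CC1=CC[C@@](CC1)(C(C)C)O | starting material
2 | (S)-terpinen-4-ol triethylsilyl ether | CC1=CC[C@@](CC1)(C(C)C)O[Si](CC)(CC)CC | intermediate
3 | ozonide (bicyclic 1,2,4-trioxolane) of 2 | CC12CC[C@@](O[Si](CC)(CC)CC)(C(C)C)CC(OO1)O2 | intermediate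
4 | (3S)-6-oxo-3-(propan-2-yl)-3-(triethylsilyloxy)heptanal | CC(=O)CC[C@@](O[Si](CC)(CC)CC)(C(C)C)CC=O | intermediate
5 | (E)-1-bromoprop-1-ene | C/C=C/Br | starting material
6 | (E)-prop-1-enylchromium dichloride (trivalent chromium) | C/C=C/[Cr](Cl)Cl | intermediate
7 | (8E)-7-hydroxy-5-(propan-2-yl)-5-(triethylsilyloxy)dec-8-en-2-one, C6 epimers | CC(=O)CC[C@@](O[Si](CC)(CC)CC)(C(C)C)CC(O)/C=C/C | intermediate
8 | (2E)-9-methyl-6-(propan-2-yl)-6-(triethylsilyloxy)deca-2,9-dien-4-ol, carbinol epimers | C=C(C)CC[C@@](O[Si](CC)(CC)CC)(C(C)C)CC(O)/C=C/C | intermediate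
9 | B-alkyl-9-BBN adduct of 8 with the carbinol as 9-BBN borinate | CC(CB1C2CCCC1CCC2)CC[C@@](O[Si](CC)(CC)CC)(C(C)C)CC(OB1C2CCCC1CCC2)/C=C/C | intermediate
10 | (8E)-2-methyl-5-(propan-2-yl)-5-(triethylsilyloxy)dec-8-ene-1,7-diol, C1 and C6 epimers | CC(CO)CC[C@@](O[Si](CC)(CC)CC)(C(C)C)CC(O)/C=C/C | intermediate
11 | (8E)-2-methyl-7-oxo-5-(propan-2-yl)-5-(triethylsilyloxy)dec-8-enoic acid, C1 epimers | CC(C(=O)O)CC[C@@](O[Si](CC)(CC)CC)(C(C)C)CC(=O)/C=C/C | intermediate
12 | (8E)-N-methoxy-N,2-dimethyl-7-oxo-5-(propan-2-yl)-5-(triethylsilyloxy)dec-8-enamide, C1 epimers | CON(C)C(=O)C(C)CC[C@@](O[Si](CC)(CC)CC)(C(C)C)CC(=O)/C=C/C | intermediate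
13 | (6Z,8E)-7-(tert-butyldimethylsilyloxy)-N-methoxy-N,2-dimethyl-5-(propan-2-yl)-5-(triethylsilyloxy)deca-6,8-dienamide, C1 epimers | CON(C)C(=O)C(C)CC[C@@](O[Si](CC)(CC)CC)(C(C)C)/C=C(O[Si](C)(C)C(C)(C)C)/C=C/C | intermediate
14 | lithium alkoxide of the chloromethyl N-methoxy-N-methyl hemiaminal from 13 | [Li]OC(CCl)(N(C)OC)C(C)CC[C@@](O[Si](CC)(CC)CC)(C(C)C)/C=C(O[Si](C)(C)C(C)(C)C)/C=C/C | intermediate
15 | (7Z,9E)-8-(tert-butyldimethylsilyloxy)-1-chloro-3-methyl-6-(propan-2-yl)-6-(triethylsilyloxy)undeca-7,9-dien-2-one, C1 epimers | ClCC(=O)C(C)CC[C@@](O[Si](CC)(CC)CC)(C(C)C)/C=C(O[Si](C)(C)C(C)(C)C)/C=C/C | intermediate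
16 | oxyallyl cation C9–C10(O)–C1 tethered to the siloxydiene (lithium-associated zwitterion) | C=C([O-])[C+](C)CC[C@@](O[Si](CC)(CC)CC)(C(C)C)/C=C(O[Si](C)(C)C(C)(C)C)/C=C/C | intermediate
17 | 6-(tert-butyldimethylsilyloxy)-4α-(triethylsilyloxy)-5βH-dauc-6-en-10-one (1β-Me, 4β-iPr, 8α-Me) | O=C1C[C@@H](C)C=C(O[Si](C)(C)C(C)(C)C)[C@@H]2[C@@]1(C)CC[C@@]2(O[Si](CC)(CC)CC)C(C)C | intermediate
18 | 4α-hydroxy-5βH-daucane-6,10-dione (1β-Me, 4β-iPr, 8α-Me) | O=C1C[C@@H](C)CC(=O)[C@@H]2[C@@]1(C)CC[C@@]2(O)C(C)C | intermediate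
19 | O4-diethylboryl chelate of 18 | O=C1C[C@@H](C)CC(=O)[C@@H]2[C@@]1(C)CC[C@@]2(OB(CC)CC)C(C)C | intermediate
20 | 4α,6α-dihydroxy-5βH-daucan-10-one | O=C1C[C@@H](C)C[C@@H](O)[C@@H]2[C@@]1(C)CC[C@@]2(O)C(C)C | intermediate
21 | 4-hydroxybenzoic acid | O=C(O)c1ccc(O)cc1 | starting material
22 | tert-butyldimethylsilyl 4-(tert-butyldimethylsilyloxy)benzoate | CC(C)(C)[Si](C)(C)OC(=O)c1ccc(O[Si](C)(C)C(C)(C)C)cc1 | intermediate
23 | 4-(tert-butyldimethylsilyloxy)benzoic acid | CC(C)(C)[Si](C)(C)Oc1ccc(cc1)C(=O)O | intermediate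
24 | 6α-[4-(tert-butyldimethylsilyloxy)benzoyloxy]-4α-hydroxy-5βH-daucan-10-one | O=C1C[C@@H](C)C[C@@H](OC(=O)c3ccc(O[Si](C)(C)C(C)(C)C)cc3)[C@@H]2[C@@]1(C)CC[C@@]2(O)C(C)C | intermediate
25 | 10-trimethylsilyl enol ether (C9=C10) and 4α-trimethylsilyl ether of 24 | C[Si](C)(C)OC1=C[C@@H](C)C[C@@H](OC(=O)c3ccc(O[Si](C)(C)C(C)(C)C)cc3)[C@@H]2[C@@]1(C)CC[C@@]2(O[Si](C)(C)C)C(C)C | intermediate
26 | 6α-[4-(tert-butyldimethylsilyloxy)benzoyloxy]-4α-(trimethylsilyloxy)-5βH-dauc-8-en-10-one | O=C1C=C(C)C[C@@H](OC(=O)c3ccc(O[Si](C)(C)C(C)(C)C)cc3)[C@@H]2[C@@]1(C)CC[C@@]2(O[Si](C)(C)C)C(C)C | intermediate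
27 | 6α-[4-(tert-butyldimethylsilyloxy)benzoyloxy]-4α-(trimethylsilyloxy)-5βH-dauc-8-en-10α-ol | O[C@H]1C=C(C)C[C@@H](OC(=O)c3ccc(O[Si](C)(C)C(C)(C)C)cc3)[C@@H]2[C@@]1(C)CC[C@@]2(O[Si](C)(C)C)C(C)C | intermediate
28 | tiglic acid | C/C=C(\C)C(=O)O | starting material
29 | tiglic 2,4,6-trichlorobenzoic anhydride | C/C=C(\C)C(=O)OC(=O)c1c(Cl)cc(Cl)cc1Cl | intermediate
30 | 6α-[4-(tert-butyldimethylsilyloxy)benzoyloxy]-10α-tigloyloxy-4α-(trimethylsilyloxy)-5βH-dauc-8-ene | C/C=C(\C)C(=O)O[C@H]1C=C(C)C[C@@H](OC(=O)c3ccc(O[Si](C)(C)C(C)(C)C)cc3)[C@@H]2[C@@]1(C)CC[C@@]2(O[Si](C)(C)C)C(C)C | intermediate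
31 | 6α-(4-hydroxybenzoyloxy)-10α-tigloyloxy-5βH-dauc-8-en-4α-ol (CNP0273650.13) | C/C=C(\C)C(=O)O[C@H]1C=C(C)C[C@@H](OC(=O)c2ccc(O)cc2)[C@@H]2[C@@]1(C)CC[C@@]2(O)C(C)C | target

**Step count and risks**

Total step count: 18. Longest linear sequence: 17 (steps 1–12 and 14–18).

Steps most likely to fail:

1. Step 10. Et3N may be alkylated by the primary C9 chloride, or enolisation may run only toward C9, so that the oxyallyl cation forms too slowly and the siloxydiene decays. A stepwise course may also close onto C6, or the extended approach may deliver the C1 epimer. Fallback, setting out from 13 and returning at 17: the leaving group is moved to C1, so that no carbon open to SN2 attack remains and only the C9 methyl has to be enolised. Amide 13 is deprotonated at C1 (LDA, THF, −78 °C) and chlorinated with hexachloroethane to the α-chloro Weinreb amide F1. MeLi (THF, −78 °C) converts this into the tertiary α-chloro methyl ketone F2, the halo ketone class for which base-mediated oxyallyl formation is best established. Et3N and LiClO4 in Et2O should then give the same cation 16 and hence 17.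

2. Step 12. The hindered tertiary C4 hydroxyl may bind boron too slowly, so that control over site (C6 against C10) and face is lost, or the free β-hydroxy ketone may open by retro-aldol cleavage of C4–C5. Fallback, setting out from 17 and returning at 20: chelation control is replaced by steric approach control on a substrate whose O4 stays silylated. Buffered fluoride (Bu4NF/AcOH, THF, −20 °C) cleaves only the silyl enol ether and gives the 4α-triethylsilyloxy diketone F3. L-Selectride (THF, −78 °C) should attack the less screened C6 carbonyl from the convex β face to give the 6α-alcohol F4. HF·pyridine then removes the triethylsilyl group to give 20.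

3. Step 16. Hydride addition to C10, which sits next to the quaternary C1, may show poor facial selectivity. Fallback, setting out from 26 and returning at 27: substrate control is replaced by reagent control in a Corey–Bakshi–Shibata reduction (2-methyl-CBS-oxazaborolidine, catecholborane, toluene, −78 °C), using the catalyst antipode that delivers hydride to the β face. This fallback makes no new compound (F0).

**Further compounds**

F1 | step 10 | (6Z,8E)-7-(tert-butyldimethylsilyloxy)-2-chloro-N-methoxy-N,2-dimethyl-5-(propan-2-yl)-5-(triethylsilyloxy)deca-6,8-dienamide | CON(C)C(=O)C(C)(Cl)CC[C@@](O[Si](CC)(CC)CC)(C(C)C)/C=C(O[Si](C)(C)C(C)(C)C)/C=C/C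
F2 | step 10 | (7Z,9E)-8-(tert-butyldimethylsilyloxy)-3-chloro-3-methyl-6-(propan-2-yl)-6-(triethylsilyloxy)undeca-7,9-dien-2-one | CC(=O)C(C)(Cl)CC[C@@](O[Si](CC)(CC)CC)(C(C)C)/C=C(O[Si](C)(C)C(C)(C)C)/C=C/C
F3 | step 12 | 4α-(triethylsilyloxy)-5βH-daucane-6,10-dione | O=C1C[C@@H](C)CC(=O)[C@@H]2[C@@]1(C)CC[C@@]2(O[Si](CC)(CC)CC)C(C)C
F4 | step 12 | 6α-hydroxy-4α-(triethylsilyloxy)-5βH-daucan-10-one | O=C1C[C@@H](C)C[C@@H](O)[C@@H]2[C@@]1(C)CC[C@@]2(O[Si](CC)(CC)CC)C(C)C
F0 | step 16 | none | none
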